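With the equivalents held, a loss of electrophile by one step between two charged partners, with no other step at work, keeps an invariant: the fraction of the charge gone follows starting concentration times time, the reduced time of second-order kinetics. Two earlier runs and the new flask share their equivalents.

| setting | violet | ochre | flask |
|---|---|---|---|
| electrophile | 0.063 M | 0.14 M | 0.094 M |
| nucleophile | 2 equiv | 2 equiv | 2.00 equiv |
| buffer base | 1 equiv | 1 equiv | 1.00 equiv |
| buffer acid | 0.10 equiv | 0.10 equiv | 0.100 equiv |
| remark | run made earlier | run made earlier |  |
| time |  |  | 15 h |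

| run | time / h | electrophile / % | target / % |
|---|---|---|---|
| violet | 1.50 | 95.2 | 2.1 |
| violet | 3.00 | 95.2 | 4.3 |
| violet | 5.00 | 91.7 | 7.4 |
| violet | 6.00 | 89.5 | 7.3 |
| violet | 8.00 | 87.6 | 9.9 |
| violet | 10.0 | 84.1 | 10.3 |
| violet | 12.0 | 83.1 | 11.4 |
| ochre | 0.667 | 96.9 | 1.6 |
| ochre | 2.00 | 90.6 | 3.7 |
| ochre | 3.00 | 86.7 | 6.7 |
| ochre | 5.00 | 82.1 | 10.8 |
| ochre | 8.00 | 73.7 | 13.3 |
| ochre | 10.0 | 71.1 | 16.9 |
| ochre | 12.0 | 68.3 | 20.6 |

(each reading ± 1 percentage point)

- part of the electrophile that has reacted at 15 h
- pH of the solution at 15 h

- a reading or a percentage of target counts all its forms, free or not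
- what has gone from electrophile into another species counts as reacted, even if it can come back
- the earlier runs do not show the pH; that part of a forecast is a guess
- a reading of electrophile is of its free form alone

I tested the invariant first. Ochre at 5.00 h and violet at 12.0 h had products of 0.700 M·h and 0.756 M·h, and had lost 17.9% and 16.9% of the charge. With a scatter of 1 percentage point, I accepted a single curve.

The flask's exposure, this product for its own charge and time, was 1.41 M·h. Ochre reached 1.40 M·h at 10.0 h, with 28.9% gone, and that was my first number.

Its weak link was a single reading from a more concentrated run. The ochre readings at 8.00 h and 12.0 h averaged 29.0% gone, so that reading was no stray. But ochre had read 1 point ahead of violet on a smaller product, so as an estimate I took that much off for the more dilute flask and stood at 27.9%.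

The forecast said 28% (25% to 31%) and pH 7.4 (5 to 9.5); its ground for the first was that “the kinetics are roughly second order”, and it called the pH a guess.

The flask gave 27.5% reacted and pH 7.54.

    electrophile + nucleophile → acid + target + leaving group (k = 0.00270 L mol⁻¹ min⁻¹)
    protonated nucleophile ⇌ nucleophile + acid, settled at all times (K = 7.90 × 10⁻⁸ M)
    buffer acid ⇌ buffer base + acid, settled at all times (K = 4.00 × 10⁻⁶ M)
    2 nucleophile → homo dimer (k = 0.00170 L mol⁻¹ min⁻¹)
    electrophile + target ⇌ idle adduct, settled at all times (K = 17.0 L mol⁻¹)
    nucleophile ⇌ dormant form (K = 0.730, k = 0.0110 min⁻¹)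

A run with half the nucleophile, its other amounts and its exposure of 1.41 M·h as in the flask, reached 15.1%, so that run left the ochre curve, and the forecast's range with it.

Read at 4.0 h, the flask has an exposure of 0.376 M·h; violet at 6.00 h stood at 0.378 M·h with 10.5% gone, and that was my figure. The computed value is 10.4%.

Readings and results are calculated on assumed constants; the scatter is artificial.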